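## Structural features

(+)-Myristinin A is a 2,4-trans-4-arylflavan: a chroman (aromatic ring A fused to the oxygen heterocycle ring C) with a 4-hydroxyphenyl group (ring B) on C2 and, joined by a carbon–carbon bond to C4, a 3-dodecanoyl-2,4,6-trihydroxyphenyl group (ring D). The only stereocentres, C2 (S) and C4 (R), are separated by the C3 methylene and hold their aryl groups on opposite faces of ring C; ring closures that run through chair-like or equilibrating intermediates tend instead to put both aryl groups equatorial, which is the cis arrangement. Several points are fragile: C2–O1 is a benzylic ether para to the ring B oxygen and can ionise under acid, which would scramble C2; the C4–ring D bond joins a doubly benzylic carbon to a phloroglucinol ring and is also acid-sensitive; the five free phenols are oxidation-prone; and the ketone has enolisable α-hydrogens that rule out strong base once it is in place. The real difficulty is therefore stereochemical and steric: a crowded C4 flanked by the two ortho oxygens of ring D, in a trans 1,3-relation to C2 that has to come from a stereospecific event. Ring A is a resorcinol whose oxygens sit on C7 and C8a and whose C4a, next to C8a, carries the C4 branch. The key step uses exactly this pattern: C8a with its oxygen and C4a are the carbonyl carbon and α-carbon of a δ-lactone whose other ring atoms are C4, C3, C2 and the oxygen on C2, and C5, C6, C7 with its oxygen and C8 are added as one 3-oxobutenyl unit. Both stereocentres can thus be set on a saturated six-membered lactone, where cis is easy, before ring A exists, and the trans relation then follows from one inversion at C2.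

## Logic of the disconnections

**22 from 21.** The four O–CH2Ph bonds are cut. All phenols are uncovered together by neutral hydrogenolysis, so the air-sensitive polyphenol exists only in the last flask. The forward step must spare the cyclic benzylic C2–O1 bond and the aryl ketone.

**21 from 18 and 19.** The bond between ring D and the acyl carbon is cut. An enolisable ketone could not pass the strongly basic construction of ring A, and the free position of ring D in 18 is the most nucleophilic carbon in the molecule, so the chain is attached late from the acid 19. The gain is that ring D travels as a symmetrical tri-ether. The forward step must choose ring D over ring A and must not ionise C2. The free C7 phenol is turned to advantage: its transient ester 20 protects the oxygen and deactivates ring A, which saves a separate protection step.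

**18 from 17.** O1–C2 is cut. Closure by displacement at C2 with inversion converts the easily made cis-derived pattern into the trans one stereospecifically. The gain is an open-chain triol without the heterocycle. The demand is a clean SN2 process at a benzylic carbon that is prone to ionise.

**17 from 14 and 15 (key disconnection).** C4a–C5 and C8–C8a are cut, which removes ring A. A complete resorcinol ring is traded for a δ-lactone and the four-carbon enone 15. The ketone oxygen of 15 becomes the C7 hydroxyl, its methyl carbon C8 and its methoxy-bearing carbon C5. One point of atom bookkeeping needs stating exactly: in 14 the oxygen on C2 is the ring oxygen and the oxygen on C8a is the carbonyl oxygen. The ring oxygen becomes the C2 hydroxyl of 17 and is the oxygen lost on going to 18, so O1 of 18 to 22 is the former carbonyl oxygen. The forward step, which passes through 16, must form carbon–carbon bonds at both ends and must leave C2 and C4 alone.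

**14 from 13.** The C4–H and C3–H bonds are removed, which introduces a C3=C4 double bond. The C4 stereocentre then becomes a consequence of the C2 centre: hydride delivered anti to the aryl group on the ring gives the cis lactone. The demand is a 1,4-reduction that spares benzyl ethers and the benzylic lactone C–O bond.

**13 from 7 and 10.** The C4–ring D bond is cut as an sp2–sp2 coupling. This gives two fragments of similar size and puts the hindered ring in last. The aryl group carries two ortho alkoxy groups, so a base-free coupling through 11 and 12 is asked for.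

**10 from 9 from 8.** One C–Br bond and three O–benzyl bonds are cut, back to the symmetrical triol 8.

**7 from 6.** The O–S bond is cut. 6 is the enol of a β-keto lactone and has only one oxygen to sulfonylate.

**6 from 2 and 3, and 2 from 1.** The bond between C2 and C3 is cut, an aldol bond made through 4 and 5. This is the only step that sets absolute configuration, and it does so catalytically. The demand is face selectivity at the aldehyde carbon of 3.

## Other disconnections considered

**Alternative 1:** The cut goes through C3–C4 and O1–C2, so ring C is assembled from an ortho-quinone methide that carries C4 with ring D and from a two-carbon enamide. In the forward sense a chiral phosphoric acid would dehydrate the racemic ortho-hydroxybenzhydrol [4-(benzyloxy)-2-hydroxyphenyl][2,4,6-tris(benzyloxy)phenyl]methanol A1 to the quinone methide and guide the addition of N-vinylacetamide A2 across C4 and the phenol oxygen. This should give the cis 2-acetamidochroman A3 with C4 set by the catalyst.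

- In its favour: rings A and D are bought as arenes, A1 would come from one addition of 11 to a salicylaldehyde, and C4 is fixed by catalysis in one convergent step under mild acid.
- Against it here: ring B is not yet in the molecule and C2 leaves the key step as an N,O-acetal. The aryl group would have to be introduced by acid ionisation to the cyclic oxocarbenium ion and capture by an oxygenated aryl nucleophile. The trans outcome would then rest on a kinetic facial preference of a cation and not on a stereospecific event; the acid threatens the C4–ring D bond; and an arene nucleophile adds ortho/para questions. The quinone methide also bears a 2,4,6-trialkoxyphenyl group at its terminus and is far more stabilised and twisted than the simple aryl cases for which this catalysis is established.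
- Comparison: on structure the alternative sets C4 directly, which is better than the relay used in the chosen plan, but it leaves C2 to a less certain step, where the chosen plan has an invertive SN2. On mechanism the two are about equal, each with one catalytic asymmetric step and one uncertain step, and the alternative's conditions are milder. On step economy the alternative would be shorter by perhaps two or three steps and is the better plan if the C2 arylation can be made trans-selective.

**Alternative 2:** The cut is C4–C4a, made on an indanone in which the future C2 is the carbonyl carbon and O1 is still missing. In the forward sense Pd(OAc)2 with a chiral bisphosphine and an amine base would convert the 2'-triflyloxychalcone A4 into the indanone A5: the aryl triflate adds to zerovalent palladium, the aryl–palladium bond adds to the β-carbon of the enone, and the palladium enolate is protonated. Because both alkene carbons end up inside the five-membered ring, this closure is formally 5-endo and is better described as an intramolecular conjugate arylation than as an exo carbopalladation.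

- In its favour: A4 would come from an aldol condensation and a triflation, all three aromatic rings are purchased, and C4 is set directly by a catalytic carbon–carbon bond formation. On this point it equals Alternative 1 and is more direct than the chosen plan.
- Against it here: the β-carbon carries the di-ortho-substituted, electron-rich ring D, which is twisted out of conjugation and makes the enone a hindered, poor acceptor. The free 2'-hydroxychalcone needed before triflation tends to close to a flavanone. After A5 the route still needs a Baeyer–Villiger ring expansion to the dihydrocoumarin A6, with a peracid in the presence of a trialkoxybenzene, and then conversion of the lactone carbonyl into CH(ring B). If ring B is added first and the resulting cyclic oxocarbenium ion is reduced, hydride should enter anti to ring D, which gives the unwanted cis isomer, so the order would have to be reduction to the lactol and then arylation, again a non-stereospecific cation capture.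
- Comparison: on structure and mechanism the C4 step is cleaner than the relay of the chosen plan, but C2 is less secure. On step economy there is no gain, since four or five steps follow the key step where the chosen plan needs one.

**Alternative 3:** The cuts are C4a–C8a, C7–C8 and C6–C7, so rings A and C are formed together from the acyclic diazo enone A7. In the forward sense irradiation would trigger a Wolff rearrangement of A7 to a vinylketene in which the ketene carbon is C7 and its α-carbon is C4a. This would add (2+2) to the tethered ethynyl ether (C8 and C8a), the cyclobutenone would open in a 4-electron electrocyclic step, and a 6-electron ring closure and tautomerisation would give the flavan-7-ol A8, which is the same compound as 18.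

- In its favour: three bonds and two rings form in one neutral, reagent-free operation. The polarity is matched, since the ketene carbon joins the alkyne carbon remote from oxygen. The C2–O bond is present from the start, so no substitution at the ionisable C2 is needed. On bonds formed per step and on avoiding the Mitsunobu closure it is better than the chosen plan, and on the free, differentiated C7 hydroxyl it is equal.
- Against it here: A7 must already hold both stereocentres in the anti relation, a fully substituted diazo carbon next to the crowded benzylic centre (not reachable by simple diazo transfer to a methyl ketone), and an ethynyl ether of a secondary p-alkoxybenzylic alcohol, a function prone to thermal elimination to a ketene and to ionisation. The tethered version that closes an oxygen heterocycle at the same time is less established than the intermolecular reaction.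
- Comparison: on mechanism it is the more elegant step; on structure the stereochemical problem is only moved to an acyclic precursor; on step economy the longer and more fragile way to A7 outweighs the gain of the cascade.

Key step: step 8

Assumption: the Ti(OiPr)4/(R)-BINOL catalyst is taken to give the (R) carbinol from aryl aldehyde 3; if the sense of induction were the opposite, (S)-BINOL would be used and nothing else in the route changes.

## Route

Step 1
Reactants: 1 2,2,6-trimethyl-4H-1,3-dioxin-4-one
Product: 2 2,2-dimethyl-6-methylidene-4-(trimethylsilyloxy)-1,3-diox-4-ene (silyl dienol ether of 1; ring O1–C2(CH3)2–O3–C4(OSiMe3)=C5H–C6(=CH2))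
Conditions: LiN(iPr)2, THF, −78 °C; Me3SiCl, −78 °C → rt; distillation
Reagents that add atoms: chlorotrimethylsilane, C[Si](C)(C)Cl
Why: Kinetic deprotonation of the vinylogous ester at the C6 methyl group gives the lithium dienolate, which Me3SiCl traps on oxygen (O-silylation of a dienolate); no stereocentre is involved, and the product is the usual nucleophile for vinylogous Mukaiyama aldol reactions.

Step 2
Reactants: 2 2,2-dimethyl-6-methylidene-4-(trimethylsilyloxy)-1,3-diox-4-ene; 3 4-(benzyloxy)benzaldehyde
Product: 6 (6R)-6-[4-(benzyloxy)phenyl]-4-hydroxy-5,6-dihydro-2H-pyran-2-one, via silyl aldol adduct 4 (not isolated), via methyl hydroxy keto ester 5 (not isolated)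
Conditions: Ti(OiPr)4 (10 mol%), (R)-BINOL (10 mol%), 4 Å molecular sieves, THF, −78 °C → rt; then K2CO3, MeOH, rt; aq KHSO4, 0 °C
Reagents that add atoms: none
Why: Vinylogous Mukaiyama aldol reaction: the Ti(OiPr)4/(R)-BINOL complex activates 3 and the dienol ether attacks through its terminal carbon, the ligand shielding one face of the aldehyde so that the carbinol centre (future C2) should form as (R). Basic methanol then cleaves the silyl ether and opens the dioxinone to 5, whose hydroxyl closes onto the methyl ester (lactonisation) with loss of acetone and without touching the C–O bond at the stereocentre. No strong acid meets the ionisable p-benzyloxybenzylic carbinol, and the acidic product can be separated from BINOL by bicarbonate extraction.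

Step 3
Reactants: 6 (6R)-6-[4-(benzyloxy)phenyl]-4-hydroxy-5,6-dihydro-2H-pyran-2-one
Product: 7 (6R)-6-[4-(benzyloxy)phenyl]-2-oxo-5,6-dihydro-2H-pyran-4-yl trifluoromethanesulfonate
Conditions: (CF3SO2)2O (1.1 equiv), Et3N (1.2 equiv), CH2Cl2, −78 °C
Reagents that add atoms: trifluoromethanesulfonic anhydride, O=S(=O)(OS(=O)(=O)C(F)(F)F)C(F)(F)F
Why: Enol triflate formation: Et3N generates the enolate of the β-keto lactone and the anhydride traps it at the C4 oxygen, the only one available. The low temperature keeps the base from opening the ring by elimination across C5–C6, so the C6 centre is untouched.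

Step 4
Reactants: 8 phloroglucinol (benzene-1,3,5-triol)
Product: 9 1,3,5-tris(benzyloxy)benzene
Conditions: BnBr (3.3 equiv), K2CO3 (4 equiv), DMF, rt → 60 °C; crystallisation
Reagents that add atoms: benzyl bromide, BrCc1ccccc1
Why: Threefold Williamson etherification; K2CO3 in DMF favours O- over C-alkylation of the phloroglucinol anions, and the symmetrical tri-ether should crystallise away from C-benzylated by-products.

Step 5
Reactants: 9 1,3,5-tris(benzyloxy)benzene
Product: 10 2-bromo-1,3,5-tris(benzyloxy)benzene
Conditions: N-bromosuccinimide (1.0 equiv), CH2Cl2, −20 → 0 °C, dark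
Reagents that add atoms: N-bromosuccinimide, O=C1CCC(=O)N1Br
Why: Electrophilic aromatic bromination of a very electron-rich arene; the three ring positions are equivalent, so only one mono-bromide can form, and one equivalent of reagent at low temperature limits a second bromination. The phenyl rings of the benzyl groups are far less reactive.

Step 6
Reactants: 10 2-bromo-1,3,5-tris(benzyloxy)benzene; 7 (6R)-6-[4-(benzyloxy)phenyl]-2-oxo-5,6-dihydro-2H-pyran-4-yl trifluoromethanesulfonate
Product: 13 (6R)-6-[4-(benzyloxy)phenyl]-4-[2,4,6-tris(benzyloxy)phenyl]-5,6-dihydro-2H-pyran-2-one, via aryllithium 11 (not isolated), via arylzinc chloride 12 (not isolated)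
Conditions: 10, n-BuLi, THF, −78 °C; ZnCl2, −78 °C → rt; then 7, Pd(OAc)2 (3 mol%), SPhos (6 mol%), THF, rt → 45 °C
Reagents that add atoms: none
Why: Negishi coupling: bromine–lithium exchange at −78 °C outruns benzylic deprotonation, transmetalation to ZnCl2 gives a non-basic aryl nucleophile that leaves the lactone alone, and the electron-poor enol triflate adds readily to zerovalent palladium. The biaryl phosphine is chosen to drive transmetalation and reductive elimination of the di-ortho-substituted aryl group; no base is present, so C6 cannot be lost through ring-opening elimination.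

Step 7
Reactants: 13 (6R)-6-[4-(benzyloxy)phenyl]-4-[2,4,6-tris(benzyloxy)phenyl]-5,6-dihydro-2H-pyran-2-one
Product: 14 (4R,6R)-6-[4-(benzyloxy)phenyl]-4-[2,4,6-tris(benzyloxy)phenyl]oxan-2-one (cis lactone)
Conditions: Cu(OAc)2 (5 mol%), 1,2-bis(diphenylphosphino)benzene (5 mol%), (EtO)2MeSiH (3 equiv), t-BuOH (3 equiv), toluene, rt
Reagents that add atoms: none
Why: Conjugate reduction by phosphine-ligated CuH (monovalent copper, regenerated by the silane): hydride goes to C4 and the copper enolate is protonated by t-BuOH. On the half-chair with the C6 aryl group pseudo-equatorial the hydride should enter anti to that aryl group, as cuprates do with 6-substituted dihydropyranones, so the new C4–H is trans to it and ring D ends cis to ring B, which is (4R). Benzyl ethers and the benzylic lactone C–O bond, which heterogeneous hydrogenation would endanger, are inert.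

Step 8
Reactants: 14 (4R,6R)-6-[4-(benzyloxy)phenyl]-4-[2,4,6-tris(benzyloxy)phenyl]oxan-2-one; 15 (E)-4-methoxybut-3-en-2-one
Product: 17 4-[(1R,3R)-3-[4-(benzyloxy)phenyl]-3-hydroxy-1-[2,4,6-tris(benzyloxy)phenyl]propyl]benzene-1,3-diol, via oxobutenyl lactone 16 (not isolated)
Conditions: LiN(iPr)2 (1.0 equiv), THF, −78 °C; 15 (1.2 equiv), −78 → 0 °C; KOtBu (3 equiv), 0 °C → rt; AcOH, 0 °C
Reagents that add atoms: none
Why: LiN(iPr)2 deprotonates C3 of 14 (future C4a), the only enolisable position, and the lithium enolate adds to the methoxy-bearing carbon of 15; attack at the ketone carbonyl is reversible on warming whereas the conjugate adduct loses methoxide for good, so the C4a–C5 bond ends in 16, which the liberated methoxide holds as a delocalised enolate. In this pentadienyl-type anion the C5–C6 bond has little double-bond character, so the side chain can turn to the cis geometry that brings the methyl group next to the lactone carbonyl. KOtBu then enolises the methyl ketone in equilibrium and its carbon (future C8) attacks the lactone carbonyl (future C8a) in a 6-(enolendo)-exo-trig Claisen closure of ring A, after which the tetrahedral intermediate expels the alkoxide on C2. Tautomerisation of the cyclohexenedione gives the resorcinol, whose dianion is the thermodynamic sink that pulls the reversible steps forward. The closest known reaction type is the consecutive Michael–Claisen (3+3) condensation of an ester enolate with a methyl ketone acceptor, which gives cyclohexane-1,3-diones from enones and resorcinols from β-alkoxy enones; here the ester is a lactone, so the leaving alkoxide stays in the molecule as the C2 hydroxyl. No stereocentre is created: C4a is stereogenic only in passing, C4–H is not acidic, and C2 keeps its C–O bond and only changes from acyloxy to hydroxy. The selectivity needed is carbon–carbon bond formation at both ends: at C4a it is secured by the single enolisable site, the preformed enolate and the irreversible loss of methoxide, and at C8 by reversibility, since O-acylation through the enolate oxygen would give an α-pyrone that is still an activated ester and can reopen, while the C-acylation product aromatises.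

Step 9
Reactants: 17 4-[(1R,3R)-3-[4-(benzyloxy)phenyl]-3-hydroxy-1-[2,4,6-tris(benzyloxy)phenyl]propyl]benzene-1,3-diol
Product: 18 (2S,4R)-2-[4-(benzyloxy)phenyl]-4-[2,4,6-tris(benzyloxy)phenyl]-3,4-dihydro-2H-chromen-7-ol (2,4-trans)
Conditions: PPh3 (1.3 equiv), diisopropyl azodicarboxylate (1.3 equiv), THF (0.02 M), 0 °C
Reagents that add atoms: none
Why: Mitsunobu etherification: the benzylic hydroxyl is activated as its oxyphosphonium ion and displaced by the ortho phenol in a 6-exo-tet SN2 closure with inversion, which turns the (R) carbinol into (2S) and so gives the 2,4-trans flavan; the C7 phenol cannot reach C2. Dilution and 0 °C favour the intramolecular SN2 over ionisation of the p-benzyloxybenzylic centre, and because C4 is fixed any leakage would show up as the separable 2,4-cis diastereomer and not as loss of enantiopurity.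

Step 10
Reactants: 18 (2S,4R)-2-[4-(benzyloxy)phenyl]-4-[2,4,6-tris(benzyloxy)phenyl]-3,4-dihydro-2H-chromen-7-ol; 19 dodecanoic acid
Product: 21 1-[2,4,6-tris(benzyloxy)-3-[(2S,4R)-2-[4-(benzyloxy)phenyl]-7-hydroxy-3,4-dihydro-2H-chromen-4-yl]phenyl]dodecan-1-one, via C7 dodecanoate ester 20 (not isolated)
Conditions: 19 (3 equiv), (CF3CO)2O (4 equiv), CH2Cl2, 0 °C; 18, 0 °C → rt; evaporate; then K2CO3 (1.5 equiv), MeOH/THF, rt
Reagents that add atoms: none
Why: Friedel–Crafts acylation by the mixed anhydride formed in the flask from 19 and (CF3CO)2O: the free position of ring D, activated by two ortho and one para alkoxy groups, is the most nucleophilic carbon in the molecule. The C7 phenol is esterified under the same conditions, which shields it and deactivates ring A toward C-acylation; basic methanol then cleaves this aryl ester, while the aryl ketone and the benzyl ethers are inert. Short contact at low temperature and removal of CF3CO2H before the methanolysis limit acid ionisation at C2.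

Step 11
Reactants: 21 1-[2,4,6-tris(benzyloxy)-3-[(2S,4R)-2-[4-(benzyloxy)phenyl]-7-hydroxy-3,4-dihydro-2H-chromen-4-yl]phenyl]dodecan-1-one
Product: 22 (+)-myristinin A, 1-[2,4,6-trihydroxy-3-[(2S,4R)-7-hydroxy-2-(4-hydroxyphenyl)-3,4-dihydro-2H-chromen-4-yl]phenyl]dodecan-1-one
Conditions: H2 (1 atm), Pd/C (10% palladium on carbon), EtOAc/MeOH, rt; work-up under argon
Reagents that add atoms: none
Why: Hydrogenolysis of the four aryl benzyl ethers under neutral conditions; the cyclic benzylic ether C2–O1 and the hydrogen-bonded aryl ketone should react much more slowly, so the reaction is stopped after four equivalents of hydrogen. Neither stereocentre is touched.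

## Compound list

1 | 2,2,6-trimethyl-4H-1,3-dioxin-4-one | CC1=CC(=O)OC(C)(C)O1 | starting material
2 | 2,2-dimethyl-6-methylidene-4-(trimethylsilyloxy)-1,3-diox-4-ene | C=C1C=C(O[Si](C)(C)C)OC(C)(C)O1 | intermediate
3 | 4-(benzyloxy)benzaldehyde | O=Cc1ccc(OCc2ccccc2)cc1 | starting material
4 | 6-[(2R)-2-[4-(benzyloxy)phenyl]-2-(trimethylsilyloxy)ethyl]-2,2-dimethyl-4H-1,3-dioxin-4-one | C[Si](C)(C)O[C@H](CC1=CC(=O)OC(C)(C)O1)c1ccc(OCc2ccccc2)cc1 | intermediate
5 | methyl (5R)-5-[4-(benzyloxy)phenyl]-5-hydroxy-3-oxopentanoate | COC(=O)CC(=O)C[C@@H](O)c1ccc(OCc2ccccc2)cc1 | intermediate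
6 | (6R)-6-[4-(benzyloxy)phenyl]-4-hydroxy-5,6-dihydro-2H-pyran-2-one | OC1=CC(=O)O[C@@H](c2ccc(OCc3ccccc3)cc2)C1 | intermediate
7 | (6R)-6-[4-(benzyloxy)phenyl]-2-oxo-5,6-dihydro-2H-pyran-4-yl trifluoromethanesulfonate | O=C1C=C(OS(=O)(=O)C(F)(F)F)C[C@H](c2ccc(OCc3ccccc3)cc2)O1 | intermediate
8 | phloroglucinol (benzene-1,3,5-triol) | Oc1cc(O)cc(O)c1 | starting material
9 | 1,3,5-tris(benzyloxy)benzene | c1ccc(COc2cc(OCc3ccccc3)cc(OCc3ccccc3)c2)cc1 | intermediate
10 | 2-bromo-1,3,5-tris(benzyloxy)benzene | Brc1c(OCc2ccccc2)cc(OCc2ccccc2)cc1OCc1ccccc1 | intermediate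
11 | [2,4,6-tris(benzyloxy)phenyl]lithium | [Li]c1c(OCc2ccccc2)cc(OCc2ccccc2)cc1OCc1ccccc1 | intermediate
12 | chloro[2,4,6-tris(benzyloxy)phenyl]zinc | Cl[Zn]c1c(OCc2ccccc2)cc(OCc2ccccc2)cc1OCc1ccccc1 | intermediate
13 | (6R)-6-[4-(benzyloxy)phenyl]-4-[2,4,6-tris(benzyloxy)phenyl]-5,6-dihydro-2H-pyran-2-one | O=C1C=C(c2c(OCc3ccccc3)cc(OCc3ccccc3)cc2OCc2ccccc2)C[C@H](c2ccc(OCc3ccccc3)cc2)O1 | intermediate
14 | (4R,6R)-6-[4-(benzyloxy)phenyl]-4-[2,4,6-tris(benzyloxy)phenyl]oxan-2-one (cis) | c1c(OCc2ccccc2)cc(OCc2ccccc2)c([C@@H]2C[C@H](c3ccc(OCc4ccccc4)cc3)OC(=O)C2)c1OCc1ccccc1 | intermediate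
15 | (E)-4-methoxybut-3-en-2-one | CO/C=C/C(C)=O | starting material
16 | (4R,6R)-6-[4-(benzyloxy)phenyl]-3-[(E)-3-oxobut-1-enyl]-4-[2,4,6-tris(benzyloxy)phenyl]oxan-2-one (C3 undefined; present as its delocalised enolate) | O=C1C(/C=C/C(C)=O)[C@H](c2c(OCc3ccccc3)cc(OCc3ccccc3)cc2OCc2ccccc2)C[C@H](c2ccc(OCc3ccccc3)cc2)O1 | intermediate
17 | 4-[(1R,3R)-3-[4-(benzyloxy)phenyl]-3-hydroxy-1-[2,4,6-tris(benzyloxy)phenyl]propyl]benzene-1,3-diol | c1c(OCc2ccccc2)cc(OCc2ccccc2)c([C@@H](c2ccc(O)cc2O)C[C@H](c2ccc(OCc3ccccc3)cc2)O)c1OCc1ccccc1 | intermediate
18 | (2S,4R)-2-[4-(benzyloxy)phenyl]-4-[2,4,6-tris(benzyloxy)phenyl]-3,4-dihydro-2H-chromen-7-ol | c1c(OCc2ccccc2)cc(OCc2ccccc2)c([C@@H]2C[C@@H](c3ccc(OCc4ccccc4)cc3)Oc3cc(O)ccc32)c1OCc1ccccc1 | intermediate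
19 | dodecanoic acid | CCCCCCCCCCCC(=O)O | starting material
20 | (2S,4R)-2-[4-(benzyloxy)phenyl]-4-[2,4,6-tris(benzyloxy)-3-dodecanoylphenyl]-3,4-dihydro-2H-chromen-7-yl dodecanoate | CCCCCCCCCCCC(=O)c1c(OCc2ccccc2)cc(OCc2ccccc2)c([C@@H]2C[C@@H](c3ccc(OCc4ccccc4)cc3)Oc3cc(OC(=O)CCCCCCCCCCC)ccc32)c1OCc1ccccc1 | intermediate
21 | 1-[2,4,6-tris(benzyloxy)-3-[(2S,4R)-2-[4-(benzyloxy)phenyl]-7-hydroxy-3,4-dihydro-2H-chromen-4-yl]phenyl]dodecan-1-one | CCCCCCCCCCCC(=O)c1c(OCc2ccccc2)cc(OCc2ccccc2)c([C@@H]2C[C@@H](c3ccc(OCc4ccccc4)cc3)Oc3cc(O)ccc32)c1OCc1ccccc1 | intermediate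
22 | (+)-myristinin A, 1-[2,4,6-trihydroxy-3-[(2S,4R)-7-hydroxy-2-(4-hydroxyphenyl)-3,4-dihydro-2H-chromen-4-yl]phenyl]dodecan-1-one | CCCCCCCCCCCC(=O)c1c(O)cc(O)c([C@@H]2C[C@@H](c3ccc(O)cc3)Oc3cc(O)ccc32)c1O | target

## Step count and least certain steps

Total step count: 11. Longest linear sequence: 9 steps (steps 1, 2, 3, 6, 7, 8, 9, 10 and 11, from 1 to 22); steps 4 and 5 make the ring D fragment, which joins in step 6.

**Step 8 (key step).** The most likely failure is proton transfer from the methyl group of 15 to the lactone enolate, or attack at the ketone carbonyl in place of conjugate addition, so that 15 condenses with itself and 14 is returned. A second weak point is slow onward reaction of the open-chain enolate if the geometry change or the second enolisation lags. The fallback sets out from 14 and returns at 17; it makes the first carbon–carbon bond under Lewis-acid conditions, where neither proton transfer nor ketone attack can compete. 14 is converted with LiN(iPr)2 and tert-butyldimethylsilyl chloride into its silyl ketene acetal tert-butyl-dimethyl-[[(2R,4R)-2-[4-(benzyloxy)phenyl]-4-[2,4,6-tris(benzyloxy)phenyl]-3,4-dihydro-2H-pyran-6-yl]oxy]silane F1. This is combined with commercial 4,4-dimethoxybutan-2-one under catalytic Me3SiOTf in CH2Cl2 at −78 °C (Mukaiyama-type addition to an acetal, in which an oxocarbenium ion is the electrophile) to give the β-methoxy ketone (4R,6R)-6-[4-(benzyloxy)phenyl]-3-(1-methoxy-3-oxobutyl)-4-[2,4,6-tris(benzyloxy)phenyl]oxan-2-one F2. KOtBu in THF then eliminates methanol to give 16 in the flask and carries the Claisen closure and aromatisation through to 17. This fallback answers the first weak point only; the closure is the same as in the main step.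

**Step 7.** The most likely failure is slow hydride transfer to C4, which is shielded on both faces by the ortho benzyloxy groups of the twisted ring D, with competing reduction of the lactone carbonyl or insufficient facial discrimination. The fallback sets out from 13 and returns at 14 and makes no new compound (F0). It replaces hydride conjugate addition by homogeneous hydrogenation with [Ir(cod)(PCy3)(py)]PF6 under H2 in CH2Cl2, a catalyst type suited to hindered trisubstituted alkenes that leaves benzyl ethers alone; hydrogen should again be delivered to the face anti to the C6 aryl group.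

**Step 6.** The most likely failure is slow transmetalation and reductive elimination of the di-ortho-alkoxy aryl group, so that 12 is lost by protonation or homocoupling while 7 decomposes. The fallback sets out from 7 and 10 and returns at 13; it reverses the polarity of the coupling so that the hindered ring is the electrophile. Borylation of 7 with bis(pinacolato)diboron (PdCl2(dppf), KOAc, dioxane, 80 °C) gives the vinyl boronate (6R)-6-[4-(benzyloxy)phenyl]-4-(4,4,5,5-tetramethyl-1,3,2-dioxaborolan-2-yl)-5,6-dihydro-2H-pyran-2-one F3. Suzuki–Miyaura coupling of F3 with 10 (Pd(OAc)2, SPhos, K3PO4, toluene/water) then gives 13.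

**Step 10.** The most likely failure is acid-induced ionisation at C2 (epimerisation toward the cis flavan) or acid cleavage of the C4–ring D bond by the CF3CO2H that is set free; a lesser risk is acylation on ring A. The fallback sets out from 18 and returns at 22; it builds the ketone without strong protic acid. Benzylation of 18 (BnBr, K2CO3, DMF) gives (2S,4R)-7-(benzyloxy)-2-[4-(benzyloxy)phenyl]-4-[2,4,6-tris(benzyloxy)phenyl]-3,4-dihydro-2H-chromene F4. Vilsmeier–Haack formylation (POCl3, DMF, 0 °C; aq NaOAc) at the free ring D position gives 2,4,6-tris(benzyloxy)-3-[(2S,4R)-7-(benzyloxy)-2-[4-(benzyloxy)phenyl]-3,4-dihydro-2H-chromen-4-yl]benzaldehyde F5. Addition of n-C11H23MgBr in THF gives 1-[2,4,6-tris(benzyloxy)-3-[(2S,4R)-7-(benzyloxy)-2-[4-(benzyloxy)phenyl]-3,4-dihydro-2H-chromen-4-yl]phenyl]dodecan-1-ol F6 as a mixture of carbinol epimers. Oxidation with Dess–Martin periodinane gives 1-[2,4,6-tris(benzyloxy)-3-[(2S,4R)-7-(benzyloxy)-2-[4-(benzyloxy)phenyl]-3,4-dihydro-2H-chromen-4-yl]phenyl]dodecan-1-one F7, and hydrogenolysis under the conditions of step 11 gives 22.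

**Step 2.** The most likely failure is insufficient facial selectivity with the electron-rich, less electrophilic aldehyde 3, for instance through an uncatalysed silyl-transfer pathway. The fallback sets out from 1 and returns at 6; it sets the carbinol centre by reduction instead of by carbon–carbon bond formation. The lithium dienolate of 1 (LiN(iPr)2, 2 equiv, THF, −78 °C) is acylated at its terminal carbon with commercial 4-(benzyloxy)benzoyl chloride to give 6-[2-[4-(benzyloxy)phenyl]-2-oxoethyl]-2,2-dimethyl-4H-1,3-dioxin-4-one F8. Asymmetric transfer hydrogenation with RuCl(p-cymene)[(R,R)-TsDPEN] in HCO2H/Et3N, which by the usual aryl ketone model should give the (R) carbinol, gives 6-[(2R)-2-[4-(benzyloxy)phenyl]-2-hydroxyethyl]-2,2-dimethyl-4H-1,3-dioxin-4-one F9. K2CO3 in methanol then converts F9 into 6 as in step 2.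

## Further compounds

F1 | step 8 | tert-butyl-dimethyl-[[(2R,4R)-2-[4-(benzyloxy)phenyl]-4-[2,4,6-tris(benzyloxy)phenyl]-3,4-dihydro-2H-pyran-6-yl]oxy]silane | CC(C)(C)[Si](C)(C)OC1=C[C@H](c2c(OCc3ccccc3)cc(OCc3ccccc3)cc2OCc2ccccc2)C[C@H](c2ccc(OCc3ccccc3)cc2)O1
F2 | step 8 | (4R,6R)-6-[4-(benzyloxy)phenyl]-3-(1-methoxy-3-oxobutyl)-4-[2,4,6-tris(benzyloxy)phenyl]oxan-2-one (epimers at C3 and at the methoxy carbon) | O=C1C(C(OC)CC(C)=O)[C@H](c2c(OCc3ccccc3)cc(OCc3ccccc3)cc2OCc2ccccc2)C[C@H](c2ccc(OCc3ccccc3)cc2)O1
F0 | step 7 | none | none
F3 | step 6 | (6R)-6-[4-(benzyloxy)phenyl]-4-(4,4,5,5-tetramethyl-1,3,2-dioxaborolan-2-yl)-5,6-dihydro-2H-pyran-2-one | O=C1C=C(B2OC(C)(C)C(C)(C)O2)C[C@H](c2ccc(OCc3ccccc3)cc2)O1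
F4 | step 10 | (2S,4R)-7-(benzyloxy)-2-[4-(benzyloxy)phenyl]-4-[2,4,6-tris(benzyloxy)phenyl]-3,4-dihydro-2H-chromene | c1c(OCc2ccccc2)cc(OCc2ccccc2)c([C@@H]2C[C@@H](c3ccc(OCc4ccccc4)cc3)Oc3cc(OCc4ccccc4)ccc32)c1OCc1ccccc1
F5 | step 10 | 2,4,6-tris(benzyloxy)-3-[(2S,4R)-7-(benzyloxy)-2-[4-(benzyloxy)phenyl]-3,4-dihydro-2H-chromen-4-yl]benzaldehyde | O=Cc1c(OCc2ccccc2)cc(OCc2ccccc2)c([C@@H]2C[C@@H](c3ccc(OCc4ccccc4)cc3)Oc3cc(OCc4ccccc4)ccc32)c1OCc1ccccc1
F6 | step 10 | 1-[2,4,6-tris(benzyloxy)-3-[(2S,4R)-7-(benzyloxy)-2-[4-(benzyloxy)phenyl]-3,4-dihydro-2H-chromen-4-yl]phenyl]dodecan-1-ol (both carbinol epimers) | CCCCCCCCCCCC(O)c1c(OCc2ccccc2)cc(OCc2ccccc2)c([C@@H]2C[C@@H](c3ccc(OCc4ccccc4)cc3)Oc3cc(OCc4ccccc4)ccc32)c1OCc1ccccc1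
F7 | step 10 | 1-[2,4,6-tris(benzyloxy)-3-[(2S,4R)-7-(benzyloxy)-2-[4-(benzyloxy)phenyl]-3,4-dihydro-2H-chromen-4-yl]phenyl]dodecan-1-one | CCCCCCCCCCCC(=O)c1c(OCc2ccccc2)cc(OCc2ccccc2)c([C@@H]2C[C@@H](c3ccc(OCc4ccccc4)cc3)Oc3cc(OCc4ccccc4)ccc32)c1OCc1ccccc1
F8 | step 2 | 6-[2-[4-(benzyloxy)phenyl]-2-oxoethyl]-2,2-dimethyl-4H-1,3-dioxin-4-one | CC1(C)OC(CC(=O)c2ccc(OCc3ccccc3)cc2)=CC(=O)O1
F9 | step 2 | 6-[(2R)-2-[4-(benzyloxy)phenyl]-2-hydroxyethyl]-2,2-dimethyl-4H-1,3-dioxin-4-one | CC1(C)OC(C[C@@H](O)c2ccc(OCc3ccccc3)cc2)=CC(=O)O1
A1 | alternative 1 | [4-(benzyloxy)-2-hydroxyphenyl][2,4,6-tris(benzyloxy)phenyl]methanol (racemic) | OC(c1ccc(OCc2ccccc2)cc1O)c1c(OCc2ccccc2)cc(OCc2ccccc2)cc1OCc1ccccc1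
A2 | alternative 1 | N-vinylacetamide | CC(=O)NC=C
A3 | alternative 1 | N-[(2R,4R)-7-(benzyloxy)-4-[2,4,6-tris(benzyloxy)phenyl]-3,4-dihydro-2H-chromen-2-yl]acetamide (2,4-cis) | c1c(OCc2ccccc2)cc(OCc2ccccc2)c([C@@H]2C[C@H](NC(C)=O)Oc3cc(OCc4ccccc4)ccc32)c1OCc1ccccc1
A4 | alternative 2 | (E)-1-[5-(benzyloxy)-2-(trifluoromethanesulfonyloxy)phenyl]-3-[2,4,6-tris(benzyloxy)phenyl]prop-2-en-1-one | O=C(/C=C/c1c(OCc2ccccc2)cc(OCc2ccccc2)cc1OCc1ccccc1)c1cc(OCc2ccccc2)ccc1OS(=O)(=O)C(F)(F)F
A5 | alternative 2 | (3R)-6-(benzyloxy)-3-[2,4,6-tris(benzyloxy)phenyl]-2,3-dihydro-1H-inden-1-one | c1c(OCc2ccccc2)cc(OCc2ccccc2)c([C@@H]2CC(=O)c3cc(OCc4ccccc4)ccc32)c1OCc1ccccc1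
A6 | alternative 2 | (4R)-7-(benzyloxy)-4-[2,4,6-tris(benzyloxy)phenyl]-3,4-dihydro-2H-chromen-2-one | c1c(OCc2ccccc2)cc(OCc2ccccc2)c([C@@H]2CC(=O)Oc3cc(OCc4ccccc4)ccc32)c1OCc1ccccc1
A7 | alternative 3 | (5S,7S)-7-[4-(benzyloxy)phenyl]-4-diazo-7-(ethynyloxy)-5-[2,4,6-tris(benzyloxy)phenyl]hept-1-en-3-one | C=CC(=O)C(=[N+]=[N-])[C@H](c1c(OCc2ccccc2)cc(OCc2ccccc2)cc1OCc1ccccc1)C[C@@H](c1ccc(OCc2ccccc2)cc1)OC#C
A8 | alternative 3 | (2S,4R)-2-[4-(benzyloxy)phenyl]-4-[2,4,6-tris(benzyloxy)phenyl]-3,4-dihydro-2H-chromen-7-ol (2,4-trans; identical with 18) | c1c(OCc2ccccc2)cc(OCc2ccccc2)c([C@@H]2C[C@@H](c3ccc(OCc4ccccc4)cc3)Oc3cc(O)ccc32)c1OCc1ccccc1
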